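The eleven-membered carbocycle is closed by forming the C2–C15 bond (numbering in the remark below) in a ring-transposing Claisen rearrangement. The target hides a γ,δ-unsaturated carbonyl retron: exocyclic methylene C17=C1 on the cyclohexane, stereocentre C2, macrocycle methylene C15 and oxygenated C14. With C14 at the ketone level, the precursor is an eleven-membered cyclic enol ether in which oxygen bridges C14 and C17 and the cyclohexene C1=C2 is the allyl partner; it comes from a macrolactone by methylenation. One [3,3] shift forms C2–C15, sets C2, unveils the exocyclic methylene and leaves the C12–C14 enone, which is later turned into the epoxy propionate.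

Key step: step 16

Remark (numbering assumed for convenience): C1 = ring carbon bearing the exocyclic methylene C17; C2 = neighbouring cyclohexane CH that also carries the macrocycle; C3 = CH2; C4 = CH–O of the six-membered ring; C5 = quaternary carbon (methyl C18); C6, C7 = cyclopentane CH2; C8 = cyclopentane CH bearing the side chain; C9 = CH(CH3) (methyl C19); C10 = CH–O; C11 = CH2; C12 = epoxide CH; C13 = epoxide C(CH3) (methyl C20); C14 = CH–O; C15 = CH2 bonded to C2; C16 = ring-fusion CH bonded to C1, C5 and C8. Compounds 1, 7, 12, 18 and 21 and all reagents are taken as commercial.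

Step 1
Reactants: 1 1,4-dioxaspiro[4.5]decan-7-one
Product: 3 (S)-8-hydroxy-1,4-dioxaspiro[4.5]decan-7-one, via aminooxy ketone 2 (not isolated)
Conditions: PhNO (0.5 equiv), D-proline (20 mol %), DMF, 0 °C; then H2 (1 atm), Pd/C (palladium metal on carbon), MeOH, 23 °C
Reagents that add atoms: nitrosobenzene, O=Nc1ccccc1
Why: Proline-catalysed α-aminoxylation through the enamine formed on the CH2 remote from the ketal, D-proline directing O-attack to the face that gives the (S) centre (mirror image of the L-proline outcome), followed by hydrogenolysis of the weak N–O bond.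

Step 2
Reactants: 3 (S)-8-hydroxy-1,4-dioxaspiro[4.5]decan-7-one
Product: 4 (S)-8-(tert-butyldiphenylsilyloxy)-1,4-dioxaspiro[4.5]decan-7-one
Conditions: tBuPh2SiCl, imidazole, DMF, 0 → 23 °C
Reagents that add atoms: tert-butyl(chloro)diphenylsilane, CC(C)(C)[Si](Cl)(c1ccccc1)c1ccccc1
Why: Imidazole-promoted silyl ether formation on the secondary alcohol; the acid-stable silyl group is chosen to survive the later aqueous acid steps and the stereocentre is not touched.

Step 3
Reactants: 4 (S)-8-(tert-butyldiphenylsilyloxy)-1,4-dioxaspiro[4.5]decan-7-one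
Product: 6 (S)-4-(tert-butyldiphenylsilyloxy)-3-methylcyclohex-2-en-1-one, via tertiary alcohol 5 (not isolated)
Conditions: MeMgBr, THF, −78 °C; then 1 M HCl, THF, 23 °C
Reagents that add atoms: methylmagnesium bromide, C[Mg]Br; water, O
Why: Grignard 1,2-addition followed by acid hydrolysis of the ketal and aldol-type dehydration of the resulting β-hydroxy ketone gives the transposed conjugated enone; the carbinol centre is destroyed and the silyloxy-bearing centre (future C4) is unchanged.

Step 4
Reactants: 6 (S)-4-(tert-butyldiphenylsilyloxy)-3-methylcyclohex-2-en-1-one; 7 2-(2-bromoethyl)-1,3-dioxolane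
Product: 9 (3S,4S)-4-(tert-butyldiphenylsilyloxy)-3-[2-(1,3-dioxolan-2-yl)ethyl]-3-methylcyclohexan-1-one, via Grignard reagent 8 (not isolated)
Conditions: 7, Mg, THF, 25 °C; then CuBr·SMe2 (20 mol %), THF/Me2S, −78 °C; 6, −78 → −20 °C; aq. NH4Cl
Reagents that add atoms: none
Why: Copper-catalysed conjugate addition of a Grignard reagent; attack anti to the neighbouring silyloxy group sets the quaternary C5 with its methyl cis to the C4 oxygen.

Step 5
Reactants: 9 (3S,4S)-4-(tert-butyldiphenylsilyloxy)-3-[2-(1,3-dioxolan-2-yl)ethyl]-3-methylcyclohexan-1-one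
Product: 11 (3aS,4S)-4-(tert-butyldiphenylsilyloxy)-3a-methyl-2,3,3a,4,5,6-hexahydro-7H-inden-7-one, via keto aldehyde 10 (not isolated)
Conditions: 1 M HCl, THF, 45 °C
Reagents that add atoms: none
Why: Acetal hydrolysis and intramolecular aldol condensation (cyclopentene annulation): the C16 enol attacks the aldehyde in a 5-exo-trig closure and dehydration gives the ring-fusion enone C1(=O)–C16=C8; no new stereocentre is formed.

Step 6
Reactants: 11 (3aS,4S)-4-(tert-butyldiphenylsilyloxy)-3a-methyl-2,3,3a,4,5,6-hexahydro-7H-inden-7-one; 12 tert-butyl[(1-methoxyethenyl)oxy]dimethylsilane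
Product: 14 methyl 2-[(1S,3aS,4S,7aR)-4-(tert-butyldiphenylsilyloxy)-3a-methyl-7-oxooctahydro-1H-inden-1-yl]acetate, via silyl enol ether 13 (not isolated)
Conditions: 12 (1.5 equiv), Sc(OTf)3 (5 mol %), CH2Cl2, −78 → −40 °C; then 1 M HCl, THF, 0 °C
Reagents that add atoms: none
Why: Mukaiyama–Michael addition to the s-cis alkylidene ketone: the ketene acetal adds to C8 anti to the axial C18 methyl and the C4 silyloxy group, and hydrolysis of the silyl enol ether protonates C16 kinetically on the face anti to the new pseudo-axial C8 arm, which gives the cis ring fusion.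

Step 7
Reactants: 14 methyl 2-[(1S,3aS,4S,7aR)-4-(tert-butyldiphenylsilyloxy)-3a-methyl-7-oxooctahydro-1H-inden-1-yl]acetate
Product: 15 methyl 2-[(1S,3aS,4S,7aR)-4-(tert-butyldiphenylsilyloxy)-3a-methyl-7-(trifluoromethylsulfonyloxy)-2,3,3a,4,5,7a-hexahydro-1H-inden-1-yl]acetate
Conditions: KN(SiMe3)2 (1.05 equiv), THF, −78 °C; PhNTf2, −78 → 0 °C
Reagents that add atoms: N-phenylbis(trifluoromethanesulfonimide), O=S(=O)(N(c1ccccc1)S(=O)(=O)C(F)(F)F)C(F)(F)F
Why: Kinetic deprotonation at the unhindered C2 methylene (not the ring-fusion methine, not the less acidic ester) and O-sulfonylation of the enolate (enol triflate formation) place the C1=C2 olefin and lock the C16 configuration.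

Step 8
Reactants: 15 methyl 2-[(1S,3aS,4S,7aR)-4-(tert-butyldiphenylsilyloxy)-3a-methyl-7-(trifluoromethylsulfonyloxy)-2,3,3a,4,5,7a-hexahydro-1H-inden-1-yl]acetate
Product: 16 methyl (2S)-2-[(1R,3aS,4S,7aR)-4-(tert-butyldiphenylsilyloxy)-3a-methyl-7-(trifluoromethylsulfonyloxy)-2,3,3a,4,5,7a-hexahydro-1H-inden-1-yl]propanoate
Conditions: LiN(iPr)2 (1.1 equiv), THF, −78 °C; MeI, −78 → −40 °C
Reagents that add atoms: iodomethane, CI
Why: Ester enolate alkylation under 1,2-induction: A(1,3) strain holds H-8 in the enolate plane and iodomethane approaches from the C7 side, away from C16 and C1, which sets C9 (the control known from C20 alkylation of steroidal C17 acetates).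

Step 9
Reactants: 16 methyl (2S)-2-[(1R,3aS,4S,7aR)-4-(tert-butyldiphenylsilyloxy)-3a-methyl-7-(trifluoromethylsulfonyloxy)-2,3,3a,4,5,7a-hexahydro-1H-inden-1-yl]propanoate
Product: 17 (2S)-2-[(1R,3aS,4S,7aR)-4-(tert-butyldiphenylsilyloxy)-3a-methyl-7-(trifluoromethylsulfonyloxy)-2,3,3a,4,5,7a-hexahydro-1H-inden-1-yl]propanal
Conditions: iBu2AlH (1.1 equiv), CH2Cl2, −78 °C; aq. KNaC4H4O6
Reagents that add atoms: none
Why: Low-temperature half-reduction of the methyl ester through the stable tetrahedral aluminate (iBu2AlH reduction); triflate and silyl ether are inert and the aldehyde is used at once so that C9 does not epimerise.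

Step 10
Reactants: 18 methyl (E)-2-methylbut-2-enoate (methyl tiglate)
Product: 19 tert-butyl[(1-methoxy-2-methylbuta-1,3-dien-1-yl)oxy]dimethylsilane (ketene acetal E/Z mixture, inconsequential)
Conditions: LiN(iPr)2, THF/DMPU, −78 °C; tBuMe2SiCl, −78 → 0 °C
Reagents that add atoms: tert-butyl(chloro)dimethylsilane, CC(C)(C)[Si](C)(C)Cl
Why: γ-Deprotonation of the enoate and O-silylation of the dienolate (silyl dienolate formation); no stereocentre is involved.

Step 11
Reactants: 17 (2S)-2-[(1R,3aS,4S,7aR)-4-(tert-butyldiphenylsilyloxy)-3a-methyl-7-(trifluoromethylsulfonyloxy)-2,3,3a,4,5,7a-hexahydro-1H-inden-1-yl]propanal; 19 tert-butyl[(1-methoxy-2-methylbuta-1,3-dien-1-yl)oxy]dimethylsilane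
Product: 20 methyl (2E,5S,6S)-5-(tert-butyldimethylsilyloxy)-2-methyl-6-[the hydrindenyl triflate unit of 17]hept-2-enoate (C4, C5, C8, C9, C16 as before; new C10 centre S)
Conditions: 19 (1.5 equiv), HNTf2 (3 mol %), CH2Cl2, −78 °C
Reagents that add atoms: none
Why: Vinylogous Mukaiyama aldol addition catalysed by the silyl triflimide formed in the flask, with silyl transfer to the aldolate oxygen: γ-attack gives the (E)-2-methyl enoate and Felkin–Anh attack on the α-methyl aldehyde sets C10 syn to the C9 methyl.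

Step 12
Reactants: 20 methyl (2E,5S,6S)-5-(tert-butyldimethylsilyloxy)-2-methyl-6-[hydrindenyl triflate unit]hept-2-enoate; 21 (tributylstannyl)methanol
Product: 22 the allylic alcohol in which the triflate of 20 is replaced by CH2OH (C17) on C1 of the C1=C2 olefin
Conditions: Pd(PPh3)4 (10 mol %), LiCl (3 equiv), 21 (1.5 equiv), 1,4-dioxane, 100 °C
Reagents that add atoms: none
Why: Stille cross-coupling of the enol triflate with the hydroxymethyl stannane installs C17 as a primary allylic alcohol; no stereocentre is touched.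

Step 13
Reactants: 22 hydroxymethyl diene ester
Product: 23 the seco acid (2E,5S,6S)-5-(tert-butyldimethylsilyloxy)-2-methyl-6-[hydroxymethyl hydrindenyl unit]hept-2-enoic acid
Conditions: LiOH·H2O, THF/MeOH/H2O, 23 °C; then 1 M HCl to pH 4
Reagents that add atoms: lithium hydroxide, [Li+].[OH-]
Why: Saponification of the methyl ester; the silyl ethers and both olefins are stable to aqueous LiOH at room temperature.

Step 14
Reactants: 23 seco acid
Product: 24 the eleven-membered macrolactone (C14 carboxyl esterified by O–C17H2; C1=C2 and (12E)-C12=C13 olefins; C4 tert-butyldiphenylsilyl ether, C10 tert-butyldimethylsilyl ether)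
Conditions: 2-methyl-6-nitrobenzoic anhydride (1.3 equiv), DMAP (6 equiv), CH2Cl2 (1 mM, syringe-pump addition), 40 °C
Reagents that add atoms: none
Why: Shiina macrolactonisation (mixed-anhydride activation and DMAP acyl transfer) under high dilution closes the eleven-membered lactone between C14 and O–C17; no stereocentre is affected.

Step 15
Reactants: 24 macrolactone
Product: 25 the eleven-membered cyclic enol ether (C14 now carries the exocyclic methylene C15; 2-alkoxy-1,3-diene C15=C14–C13=C12)
Conditions: Cp2TiMe2 (3 equiv), toluene, 70 °C, dark; filtration through basic alumina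
Reagents that add atoms: dimethyltitanocene, C[Ti](C)(C1C=CC=C1)C1C=CC=C1
Why: Petasis methylenation of the lactone carbonyl through titanocene methylidene (carbonyl olefination); silyl ethers and olefins are inert and the mild temperature avoids premature rearrangement.

Step 16
Reactants: 25 cyclic enol ether
Product: 26 the tricyclic enone (eleven-membered carbocycle closed; C14 ketone conjugated to (12E)-C12=C13; exocyclic methylene C17=C1; new C2 centre as in the target)
Conditions: mesitylene (2 mM), Et3N (5 mol %), base-washed sealed tube, 150 °C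
Reagents that add atoms: none
Why: Thermal concerted [3,3]-sigmatropic (Claisen) rearrangement of the allyl vinyl ether C15=C14–O–C17–C1=C2: the O–C17 bond breaks while C15 bonds to C2, C1=C17 and the C14 carbonyl appear, and conjugation of the new ketone with C12=C13 makes the step irreversible. The closest known reaction type is the methylenation/Claisen sequence of lactone-derived 2-methylene oxacycles that converts oxacycles into carbocyclic ketones. The eleven-membered carbocycle is closed by transposition of the eleven-membered oxacycle (ring size retained) through a boat-like bicyclo[7.2.2] transition state, suprafacial on the C17–C1=C2 allyl unit. The new stereocentre C2 is controlled by the cis-fused cyclopentane: C6 and C8 shield the concave face of the cyclohexene, so the oxa-allyl fragment stacks on the convex face (syn to H-16 and C18) and C15 is delivered anti to the C16–C8 bond, as the target requires. The step needs this facial selectivity and survival of the acid-labile enol ether; the first is secured by the ring fusion and the seven-atom tether that leaves C16 from the opposite face, the second by base-washed glassware and a trace of Et3N. The E geometry of C12=C13 is not touched.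

Step 17
Reactants: 26 tricyclic enone
Product: 27 the (14R)-allylic alcohol (bis-silyl ether)
Conditions: (S)-2-methyl-CBS-oxazaborolidine (1.0 equiv), BH3·SMe2 (1.2 equiv), toluene, −40 °C; MeOH quench
Reagents that add atoms: none
Why: Corey–Bakshi–Shibata reduction: the alkenyl group acts as the large and C15 as the small substituent, so the (S)-oxazaborolidine delivers hydride 1,2-selectively to give the (R)-configured C14 carbinol.

Step 18
Reactants: 27 allylic alcohol bis-silyl ether
Product: 28 the triene triol (free hydroxyls at C4, C10 and C14)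
Conditions: Bu4NF (6 equiv), THF, 50 °C; aq. NH4Cl
Reagents that add atoms: none
Why: Fluoride-mediated cleavage of both silyl ethers (desilylation); olefins and carbinol stereocentres are unaffected.

Step 19
Reactants: 28 triene triol
Product: 29 the 12,13-epoxy triol (epoxide configured as in the target)
Conditions: L-fructose-derived Shi ketone (enantiomer of the usual D-fructose catalyst, 30 mol %), Oxone (2KHSO5·KHSO4·K2SO4), K2CO3, Bu4NHSO4, MeCN/CH2(OMe)2/aq. Na2B4O7 buffer (pH 10.5), 0 °C
Reagents that add atoms: potassium peroxymonosulfate, [K+].[O-]S(=O)(=O)OO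
Why: Shi asymmetric epoxidation: the chiral dioxirane reacts with the electron-rich (E)-trisubstituted C12=C13 olefin in preference to the 1,1-disubstituted C1=C17 olefin, this ketone enantiomer delivers oxygen to the face that gives the target configuration at C12 and C13 (threo to the C14 oxygen), and the E geometry fixes C11 and C14 trans on the epoxide.

Step 20
Reactants: 29 epoxy triol
Product: 30 the target, 4,10,14-tripropanoate of the 12,13-epoxy triol (CNP0332420.1)
Conditions: (EtCO)2O (10 equiv), DMAP (1 equiv), Et3N, CH2Cl2, 23 → 40 °C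
Reagents that add atoms: propanoic anhydride, CCC(=O)OC(=O)CC
Why: DMAP-catalysed acylation (esterification) of the three secondary alcohols, including the hindered C4 and C14 hydroxyls; the epoxide is stable under these non-acidic conditions and no stereocentre changes.

Compound list
1 | 1,4-dioxaspiro[4.5]decan-7-one | O=C1CCCC2(C1)OCCO2 | starting material
2 | (S)-8-(phenylaminooxy)-1,4-dioxaspiro[4.5]decan-7-one | O=C1CC2(OCCO2)CC[C@@H]1ONc1ccccc1 | intermediate
3 | (S)-8-hydroxy-1,4-dioxaspiro[4.5]decan-7-one | O=C1CC2(OCCO2)CC[C@@H]1O | intermediate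
4 | (S)-8-(tert-butyldiphenylsilyloxy)-1,4-dioxaspiro[4.5]decan-7-one | O=C1CC2(OCCO2)CC[C@@H]1O[Si](c1ccccc1)(c1ccccc1)C(C)(C)C | intermediate
5 | (8S)-8-(tert-butyldiphenylsilyloxy)-7-methyl-1,4-dioxaspiro[4.5]decan-7-ol (either C7 epimer) | CC1(O)CC2(OCCO2)CC[C@@H]1O[Si](c1ccccc1)(c1ccccc1)C(C)(C)C | intermediate
6 | (S)-4-(tert-butyldiphenylsilyloxy)-3-methylcyclohex-2-en-1-one | O=C1CC[C@H](O[Si](c2ccccc2)(c2ccccc2)C(C)(C)C)C(C)=C1 | intermediate
7 | 2-(2-bromoethyl)-1,3-dioxolane | BrCCC1OCCO1 | starting material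
8 | [2-(1,3-dioxolan-2-yl)ethyl]magnesium bromide | Br[Mg]CCC1OCCO1 | intermediate
9 | (3S,4S)-4-(tert-butyldiphenylsilyloxy)-3-[2-(1,3-dioxolan-2-yl)ethyl]-3-methylcyclohexan-1-one | O=C1CC[C@H](O[Si](c5ccccc5)(c5ccccc5)C(C)(C)C)[C@@](C)(CCC2OCCO2)C1 | intermediate
10 | 3-[(1S,2S)-2-(tert-butyldiphenylsilyloxy)-1-methyl-5-oxocyclohexyl]propanal | O=C1CC[C@H](O[Si](c5ccccc5)(c5ccccc5)C(C)(C)C)[C@@](C)(CCC=O)C1 | intermediate
11 | (3aS,4S)-4-(tert-butyldiphenylsilyloxy)-3a-methyl-2,3,3a,4,5,6-hexahydro-7H-inden-7-one | O=C1CC[C@H](O[Si](c5ccccc5)(c5ccccc5)C(C)(C)C)[C@@]2(C)CCC=C12 | intermediate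
12 | tert-butyl[(1-methoxyethenyl)oxy]dimethylsilane | C=C(OC)O[Si](C)(C)C(C)(C)C | starting material
13 | tert-butyldimethylsilyl enol ether of 14 (C1–OSi, C1=C16) | CC(C)(C)[Si](C)(C)OC1=C2[C@H](CC(=O)OC)CC[C@]2(C)[C@@H](O[Si](c5ccccc5)(c5ccccc5)C(C)(C)C)CC1 | intermediate
14 | methyl 2-[(1S,3aS,4S,7aR)-4-(tert-butyldiphenylsilyloxy)-3a-methyl-7-oxooctahydro-1H-inden-1-yl]acetate | O=C1CC[C@H](O[Si](c5ccccc5)(c5ccccc5)C(C)(C)C)[C@@]3(C)CC[C@@H](CC(=O)OC)[C@@H]13 | intermediate
15 | methyl 2-[(1S,3aS,4S,7aR)-4-(tert-butyldiphenylsilyloxy)-3a-methyl-7-(trifluoromethylsulfonyloxy)-2,3,3a,4,5,7a-hexahydro-1H-inden-1-yl]acetate | O=S(=O)(OC1=CC[C@H](O[Si](c5ccccc5)(c5ccccc5)C(C)(C)C)[C@@]3(C)CC[C@@H](CC(=O)OC)[C@@H]13)C(F)(F)F | intermediate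
16 | methyl (2S)-2-[(1R,3aS,4S,7aR)-4-(tert-butyldiphenylsilyloxy)-3a-methyl-7-(trifluoromethylsulfonyloxy)-2,3,3a,4,5,7a-hexahydro-1H-inden-1-yl]propanoate | O=S(=O)(OC1=CC[C@H](O[Si](c5ccccc5)(c5ccccc5)C(C)(C)C)[C@@]3(C)CC[C@@H]([C@H](C)C(=O)OC)[C@@H]13)C(F)(F)F | intermediate
17 | (2S)-2-[(1R,3aS,4S,7aR)-4-(tert-butyldiphenylsilyloxy)-3a-methyl-7-(trifluoromethylsulfonyloxy)-2,3,3a,4,5,7a-hexahydro-1H-inden-1-yl]propanal | O=S(=O)(OC1=CC[C@H](O[Si](c5ccccc5)(c5ccccc5)C(C)(C)C)[C@@]3(C)CC[C@@H]([C@H](C)C=O)[C@@H]13)C(F)(F)F | intermediate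
18 | methyl (E)-2-methylbut-2-enoate | C/C=C(\C)C(=O)OC | starting material
19 | tert-butyl[(1-methoxy-2-methylbuta-1,3-dien-1-yl)oxy]dimethylsilane | C=CC(C)=C(OC)O[Si](C)(C)C(C)(C)C | intermediate
20 | methyl (2E,5S,6S)-5-(tert-butyldimethylsilyloxy)-2-methyl-6-[hydrindenyl triflate unit]hept-2-enoate | O=S(=O)(OC1=CC[C@H](O[Si](c5ccccc5)(c5ccccc5)C(C)(C)C)[C@@]3(C)CC[C@@H]([C@H](C)[C@@H](O[Si](C)(C)C(C)(C)C)C/C=C(\C)C(=O)OC)[C@@H]13)C(F)(F)F | intermediate
21 | (tributylstannyl)methanol | OC[Sn](CCCC)(CCCC)CCCC | starting material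
22 | methyl (2E,5S,6S)-5-(tert-butyldimethylsilyloxy)-2-methyl-6-[7-(hydroxymethyl) hydrindenyl unit]hept-2-enoate | OCC1=CC[C@H](O[Si](c5ccccc5)(c5ccccc5)C(C)(C)C)[C@@]3(C)CC[C@@H]([C@H](C)[C@@H](O[Si](C)(C)C(C)(C)C)C/C=C(\C)C(=O)OC)[C@@H]13 | intermediate
23 | seco acid, the carboxylic acid of 22 | OCC1=CC[C@H](O[Si](c5ccccc5)(c5ccccc5)C(C)(C)C)[C@@]3(C)CC[C@@H]([C@H](C)[C@@H](O[Si](C)(C)C(C)(C)C)C/C=C(\C)C(=O)O)[C@@H]13 | intermediate
24 | eleven-membered macrolactone (C14(=O)–O–C17; C1=C2; (12E); 4-O-silyl, 10-O-silyl) | C12=CC[C@H](O[Si](c5ccccc5)(c5ccccc5)C(C)(C)C)[C@@]3(C)CC[C@@H]([C@H](C)[C@@H](O[Si](C)(C)C(C)(C)C)C/C=C(\C)C(=O)OC2)[C@@H]13 | intermediate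
25 | eleven-membered cyclic enol ether (C14=C15 exocyclic methylene on the oxacycle) | C12=CC[C@H](O[Si](c5ccccc5)(c5ccccc5)C(C)(C)C)[C@@]3(C)CC[C@@H]([C@H](C)[C@@H](O[Si](C)(C)C(C)(C)C)C/C=C(\C)C(=C)OC2)[C@@H]13 | intermediate
26 | tricyclic enone (C14 ketone, (12E)-olefin, C1=C17 methylene, bis-silyl ether) | C=C1[C@H]2C[C@H](O[Si](c5ccccc5)(c5ccccc5)C(C)(C)C)[C@@]3(C)CC[C@@H]([C@H](C)[C@@H](O[Si](C)(C)C(C)(C)C)C/C=C(\C)C(=O)C2)[C@@H]13 | intermediate
27 | (14R)-allylic alcohol, bis-silyl ether | C=C1[C@H]2C[C@H](O[Si](c5ccccc5)(c5ccccc5)C(C)(C)C)[C@@]3(C)CC[C@@H]([C@H](C)[C@@H](O[Si](C)(C)C(C)(C)C)C/C=C(\C)[C@H](O)C2)[C@@H]13 | intermediate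
28 | triene triol (4-OH, 10-OH, 14-OH) | C=C1[C@H]2C[C@H](O)[C@@]3(C)CC[C@@H]([C@H](C)[C@@H](O)C/C=C(\C)[C@H](O)C2)[C@@H]13 | intermediate
29 | 12,13-epoxy triol | C=C1[C@H]2C[C@H](O)[C@@]3(C)CC[C@@H]([C@H](C)[C@@H](O)C[C@@H]4O[C@@]4(C)[C@H](O)C2)[C@@H]13 | intermediate
30 | CNP0332420.1, the 4,10,14-tripropanoate of the 12,13-epoxy triol | C=C1[C@H]2C[C@H](OC(=O)CC)[C@@]3(C)CC[C@@H]([C@H](C)[C@@H](OC(=O)CC)C[C@@H]4O[C@@]4(C)[C@H](OC(=O)CC)C2)[C@@H]13 | target

Total step count: 20. Longest linear sequence: 19 (steps 1–9 and 11–20; step 10 is a one-step side branch).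

Steps most likely to fail

Step 16. The [3,3] shift may stall because the eleven-membered enol ether cannot reach the boat-like geometry. It may instead deliver C15 to the concave face (epimer at C2), or the enol ether may hydrolyse before it rearranges. The fallback forms the same C2–C15 bond by a ring-contracting Carroll rearrangement of a thirteen-membered β-keto lactone, in which the tether spans C15 and C1 and a chair-like array is accessible. It sets out from macrolactone 24. Claisen condensation with LiCH2CO2tBu (from tert-butyl acetate and LiN(iPr)2, THF, −78 °C) opens the lactone to the hydroxy tert-butyl β-keto ester F1. Heating in toluene (110 °C, high dilution) generates the acylketene, which is trapped by the C17 hydroxyl to give the thirteen-membered β-keto lactone F2. Further heating (xylene, 160 °C) effects the [3,3] shift of its enol form to the β-keto acid F3, which loses carbon dioxide in the flask and comes back to the route at enone 26.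

Step 14. Intermolecular acylation (diolide and oligomer formation) may outrun closure of the strained eleven-membered lactone, and the activated enoate may isomerise. The fallback closes the same ring by a C–C bond (C1–C17) instead of the C–O bond. It sets out from triflate ester 20. Hydrolysis with Me3SnOH (1,2-dichloroethane, 80 °C) gives the triflate acid F4. Esterification with 21 (N-ethyl-N'-(3-dimethylaminopropyl)carbodiimide hydrochloride, DMAP) gives the (tributylstannyl)methyl ester F5. Intramolecular Stille coupling (Pd2(dba)3, AsPh3, LiCl, N-methylpyrrolidone, high dilution, 60 °C) then comes back to the route at macrolactone 24.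

Step 19. Facial selectivity may be poor through mismatch between the chiral dioxirane and the macrocycle conformation, and the exocyclic methylene may be oxidised competitively. The fallback uses hydroxyl-directed epoxidation and inversion. It sets out from enone 26. Reduction with (R)-2-methyl-CBS-oxazaborolidine and BH3·SMe2 gives the C14-epimeric allylic alcohol F6. VO(acac)2 and tBuOOH (CH2Cl2, 0 °C) epoxidise only the allylic alcohol olefin, syn to the hydroxyl (erythro), to give the epoxy alcohol F7 with the target configuration at C12 and C13. Mitsunobu esterification with propanoic acid (PPh3, diisopropyl azodicarboxylate, toluene) inverts C14 and gives the 14-propanoate F8. Bu4NF removes both silyl groups to give the diol F9, and acylation with (EtCO)2O and DMAP comes back to the route at target 30.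

Further compounds
F1 | step 16 | tert-butyl β-keto ester with free C17 hydroxyl (C14 ketone, C15 methylene, tert-butyl ester) | OCC1=CC[C@H](O[Si](c5ccccc5)(c5ccccc5)C(C)(C)C)[C@@]3(C)CC[C@@H]([C@H](C)[C@@H](O[Si](C)(C)C(C)(C)C)C/C=C(\C)C(=O)CC(=O)OC(C)(C)C)[C@@H]13
F2 | step 16 | thirteen-membered β-keto lactone | C12=CC[C@H](O[Si](c5ccccc5)(c5ccccc5)C(C)(C)C)[C@@]3(C)CC[C@@H]([C@H](C)[C@@H](O[Si](C)(C)C(C)(C)C)C/C=C(\C)C(=O)CC(=O)OC2)[C@@H]13
F3 | step 16 | C15-carboxy derivative of 26 (β-keto acid, either C15 epimer) | C=C1[C@H]2C[C@H](O[Si](c5ccccc5)(c5ccccc5)C(C)(C)C)[C@@]3(C)CC[C@@H]([C@H](C)[C@@H](O[Si](C)(C)C(C)(C)C)C/C=C(\C)C(=O)C2C(=O)O)[C@@H]13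
F4 | step 14 | carboxylic acid of triflate ester 20 | O=S(=O)(OC1=CC[C@H](O[Si](c5ccccc5)(c5ccccc5)C(C)(C)C)[C@@]3(C)CC[C@@H]([C@H](C)[C@@H](O[Si](C)(C)C(C)(C)C)C/C=C(\C)C(=O)O)[C@@H]13)C(F)(F)F
F5 | step 14 | (tributylstannyl)methyl ester of F4 | O=S(=O)(OC1=CC[C@H](O[Si](c5ccccc5)(c5ccccc5)C(C)(C)C)[C@@]3(C)CC[C@@H]([C@H](C)[C@@H](O[Si](C)(C)C(C)(C)C)C/C=C(\C)C(=O)OC[Sn](CCCC)(CCCC)CCCC)[C@@H]13)C(F)(F)F
F6 | step 19 | C14 epimer of allylic alcohol 27 | C=C1[C@H]2C[C@H](O[Si](c5ccccc5)(c5ccccc5)C(C)(C)C)[C@@]3(C)CC[C@@H]([C@H](C)[C@@H](O[Si](C)(C)C(C)(C)C)C/C=C(\C)[C@@H](O)C2)[C@@H]13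
F7 | step 19 | 12,13-epoxy alcohol, C14 epimeric, bis-silyl ether | C=C1[C@H]2C[C@H](O[Si](c5ccccc5)(c5ccccc5)C(C)(C)C)[C@@]3(C)CC[C@@H]([C@H](C)[C@@H](O[Si](C)(C)C(C)(C)C)C[C@@H]4O[C@@]4(C)[C@@H](O)C2)[C@@H]13
F8 | step 19 | 12,13-epoxy 14-propanoate with target C14 configuration, bis-silyl ether | C=C1[C@H]2C[C@H](O[Si](c5ccccc5)(c5ccccc5)C(C)(C)C)[C@@]3(C)CC[C@@H]([C@H](C)[C@@H](O[Si](C)(C)C(C)(C)C)C[C@@H]4O[C@@]4(C)[C@H](OC(=O)CC)C2)[C@@H]13
F9 | step 19 | 12,13-epoxy 4,10-diol 14-propanoate | C=C1[C@H]2C[C@H](O)[C@@]3(C)CC[C@@H]([C@H](C)[C@@H](O)C[C@@H]4O[C@@]4(C)[C@H](OC(=O)CC)C2)[C@@H]13
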